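**Plan**

1. Locants: unit A = O2–C1(=O)–C7a=C3a–C3(=C8–C11), ring A = C3a–C4–C5–C6–C7–C7a; unit B primed: lactone C1′(=O)–O2′–C3′, ring B = C6–C7–C7a′–C3a′–C3′, ring C = C7a′–C7′=C6′–C5′–C4′–C3a′, butanoyl C8′–C11′; β = face of ring B carrying C7′ and C4′, α = face of C1′.
2. Cuts, in order: C8′=O and C3=C8 (late oxidation, aldol–dehydration); C5–C6 of ring A (6-endo radical closure of a C6 radical onto a 4-vinylbutenolide); C6–I and O2′–C3′ (iodolactonisation of a C6=C3′ cyclopentene by the C1′ amide); C7–C7a (Pd allylic alkylation of tetronic acid); C3′–C3a′ (benzoin); C7a′–C7 (Birch reductive alkylation of an anisamide).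
3. Forward: ring C from the arene with quaternary C7a′ → ring B → butenolide ring attached at C7 → lactone bridge → ring A last; the C8–C11 chain and the C8′ ketone are finished afterwards without any ring closure.
4. Enabling feature: C1′ on C7a′ and C3′ are 1,3-cis across ring B, so the lactone can only bridge the α face (2-oxabicyclo[2.2.1]heptan-3-one) and the anti iodine lands on C6β, the face that already holds the C7 butenolide; the dienyl lactone C7a=C3a–C4=C5 has its terminus C5 six atoms from the C6 radical.
5. Stereochemistry: one bought stereocentre (prolinol ether auxiliary) sets C7a′; C3a′ (cis fusion), C3′–O (convex-face addition), C7 (double inversion through π-allyl Pd), C3′ (tethered lactonisation) and C6 (cis fusion in the key step) are relayed; the auxiliary leaves in the lactonisation.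

Key step: step 13

Assumption: the (R)-prolinol ether amide is taken to steer the bromide to the enolate face that gives the (S)-configured C7a′ drawn in 6; were the sense opposite, the commercial (S)-auxiliary would be used with all later steps unchanged; C8′ is carried as a mixture of both epimers (no descriptor in the SMILES) until step 17.

Step 1
Reactants: 1 2-methoxybenzoyl chloride; 2 (R)-2-(methoxymethyl)pyrrolidine
Product: 3 (R)-N-(2-methoxybenzoyl)-2-(methoxymethyl)pyrrolidine
Conditions: Et3N, CH2Cl2, 0 °C → rt
Reagents that add atoms: none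
Why: N-acylation of the secondary amine by the acid chloride (Schotten–Baumann type) should give the tertiary benzamide without touching the auxiliary stereocentre.

Step 2
Reactants: 3 (R)-N-(2-methoxybenzoyl)-2-(methoxymethyl)pyrrolidine; 4 3-bromo-1,1-dimethoxypropane
Product: 6 (1S)-1-(3,3-dimethoxypropyl)-2-methoxycyclohexa-2,5-diene-1-carboxamide of the auxiliary, via potassium amide enolate 5 (not isolated)
Conditions: K, NH3(l)/THF, t-BuOH (1 equiv), −78 °C; then 4, −78 °C → rt
Reagents that add atoms: none
Why: Birch reduction–alkylation of a chiral 2-methoxybenzamide: the chelated amide enolate should be alkylated at C7a′ on the face dictated by the auxiliary, which sets the quaternary stereocentre and leaves the C6′=C7′ alkene and the C3a′ enol ether in place.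

Step 3
Reactants: 6 Birch alkylation product
Product: 7 keto aldehyde (C3a′ ketone; C3′ aldehyde at the end of the C7–C6 chain)
Conditions: 1 M HCl (aq), THF, rt → 40 °C
Reagents that add atoms: water (O)
Why: Acid hydrolysis of the enol ether and of the dimethyl acetal should unmask both carbonyl groups, the β,γ-alkene C6′=C7′ being unable to move into conjugation because C7a′ is quaternary.

Step 4
Reactants: 7 keto aldehyde
Product: 8 cis-fused α-ketol (ring B closed; C3′ ketone; C3a′–OH)
Conditions: 3-benzyl-5-(2-hydroxyethyl)-4-methylthiazolium chloride (20 mol%), DBU (20 mol%), t-BuOH, 40 °C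
Reagents that add atoms: none
Why: Carbene-catalysed intramolecular crossed benzoin reaction: the acyl anion equivalent formed from the aldehyde should add to the C3a′ ketone to close the five-membered ring B (C3′–C3a′ bond), the configuration of the carbinol being irrelevant because its oxygen is removed next.

Step 5
Reactants: 8 cis-fused α-ketol
Product: 9 (3aS,7aS) cis-fused bicyclic ketone
Conditions: SmI2 (2.5 equiv), THF–MeOH, −78 °C
Reagents that add atoms: none
Why: SmI2 reduction of an α-hydroxy ketone should cleave the C3a′–O bond through the samarium enolate, and protonation of this epimerisable α-centre should give the more stable cis-fused hydrindenone with C3a′–H on the α face.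

Step 6
Reactants: 9 cis-fused bicyclic ketone
Product: 11 (3aR,7aS) enone (C3′=O; C6=C7), via trimethylsilyl enol ether 10 (not isolated)
Conditions: LDA, TMSCl, THF, −78 °C; then Pd(OAc)2 (1.1 equiv), MeCN, rt
Reagents that add atoms: none
Why: Saegusa–Ito oxidation: kinetic deprotonation at the C6 methylene (not at the ring-fusion methine) should give the silyl enol ether, which Pd(II) dehydrogenates to the C6=C7 enone.

Step 7
Reactants: 12 butanal; 13 tributyltin hydride
Product: 15 tributyl[1-(methoxymethoxy)butyl]stannane (racemic), via lithium 1-(tributylstannyl)butan-1-olate 14 (not isolated)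
Conditions: LDA, THF, 0 °C; then 12, −78 °C; then MOMCl, −78 °C → rt
Reagents that add atoms: chloromethyl methyl ether (COCCl)
Why: Addition of tributylstannyllithium to the aldehyde and O-alkylation of the alkoxide should give the α-alkoxystannane, a storable precursor of the α-alkoxy organolithium that carries C8′–C11′.

Step 8
Reactants: 11 enone; 15 tributyl[1-(methoxymethoxy)butyl]stannane
Product: 18 tertiary allylic methyl carbonate (3′β-OCO2Me; 3′α-CH(OMOM)Pr; C6=C7), via 1-(methoxymethoxy)butyllithium 16 (not isolated), via lithium 3′β-alkoxide 17 (not isolated)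
Conditions: 15, n-BuLi, THF, −78 °C; then 11, −78 °C; then ClCO2Me, −78 → 0 °C
Reagents that add atoms: methyl chloroformate (COC(=O)Cl)
Why: Tin–lithium exchange should give the α-alkoxy organolithium, which adds 1,2 to the enone from the convex α face (anti to ring C, helped by lithium coordination to the amide carbonyl on that face) so that the new C3′–O bond is β, and the alkoxide is trapped as the carbonate.

Step 9
Reactants: 18 tertiary allylic methyl carbonate; 19 tetronic acid
Product: 20 3-substituted tetronic acid (C7–C7a bond on the β face; C6=C3′)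
Conditions: Pd2(dba)3·CHCl3 (2.5 mol%), dppe (6 mol%), THF, 50 °C
Reagents that add atoms: none
Why: Tsuji–Trost allylic alkylation: Pd(0) should ionise the β-carbonate with inversion (Pd on the α face) and the soft tetronate carbon should attack the less substituted allyl terminus C7 anti to Pd, so that C7–C7a forms on the β face (net retention with allylic transposition) and the trisubstituted C6=C3′ alkene results.

Step 10
Reactants: 20 3-substituted tetronic acid
Product: 21 enol triflate (C3a–OTf)
Conditions: PhNTf2, Et3N, CH2Cl2, 0 °C → rt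
Reagents that add atoms: N-phenylbis(trifluoromethanesulfonimide) (O=S(=O)(N(c1ccccc1)S(=O)(=O)C(F)(F)F)C(F)(F)F)
Why: O-Sulfonylation of the vinylogous acid should give the β-acyl vinyl triflate under conditions that leave the tertiary amide alone.

Step 11
Reactants: 21 enol triflate; 22 tributyl(vinyl)stannane
Product: 23 4-vinylbutenolide (C4=C5 on C3a)
Conditions: Pd(PPh3)4 (5 mol%), LiCl, THF, 65 °C
Reagents that add atoms: none
Why: Stille coupling of the electron-poor vinyl triflate should install the vinyl group and complete the C7a=C3a–C4=C5 dienyl lactone.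

Step 12
Reactants: 23 4-vinylbutenolide
Product: 25 6β-iodo bridged lactone, via cyclic iminium ether iodide 24 (not isolated)
Conditions: I2, NaHCO3, THF–H2O (1:1), 0 °C → rt
Reagents that add atoms: iodine (II); water (O)
Why: Iodolactonisation with amide participation: the amide oxygen, held on the α face at C7a′, should open the iodonium of the trisubstituted C6=C3′ alkene at the tertiary carbon C3′ (5-exo, Markovnikov) so that iodine ends on C6β, and hydrolysis of the iminium ether releases the auxiliary and leaves the bridged lactone.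

Step 13
Reactants: 25 6β-iodo bridged lactone
Product: 26 pentacyclic bis-lactone with ring A closed (C3 still CH2; C8′–OMOM)
Conditions: (Me3Si)3SiH (slow addition), AIBN (cat.), PhH (0.01 M), 80 °C
Reagents that add atoms: none
Why: Iodine abstraction by the silyl radical should give the secondary 2-oxabicyclo[2.2.1]hept-6-yl radical at C6, which adds to C5, the terminal carbon of the C7a=C3a–C4=C5 dienyl lactone, and the ester-stabilised allyl radical (C4–C3a–C7a) takes hydrogen from the silane at the less hindered C4, restoring the tetrasubstituted butenolide. The closest known reaction type is the reductive radical cyclisation of iodolactones with a stannane or silane, here in its 6-endo variant onto the terminus of a conjugated diene (an intramolecular Giese-type 1,6-addition). Ring A is closed in the 6-endo-trig mode. The new stereocentre C6 is fixed by C7: the tether C7–C7a=C3a–C4 starts on the β (exo) face and can reach the planar C6 radical only from that face, so the A/B fusion is cis and C6–H ends α. The step needs 6-endo over 5-exo closure and cyclisation over premature reduction; the first is secured by attack at the unsubstituted diene terminus, which gives a delocalised radical whereas 5-exo would give a primary radical in a strained bicyclo[3.3.0]octene, the second by the slow hydrogen donor kept at low concentration.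

Step 14
Reactants: 26 pentacyclic bis-lactone; 12 butanal
Product: 28 C3-(1-hydroxybutyl) butenolide (mixture at C3 and C8), via 2-silyloxyfuran 27 (not isolated)
Conditions: TBSOTf, Et3N, CH2Cl2, 0 °C; then 12, BF3·OEt2, −78 °C
Reagents that add atoms: none
Why: Soft enolisation of the butenolide should give the 2-silyloxyfuran, which undergoes a vinylogous Mukaiyama aldol addition to butanal at C3, the only free furan position, the bridged lactone having no α-hydrogen; both new stereocentres disappear in the next step.

Step 15
Reactants: 28 C3-(1-hydroxybutyl) butenolide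
Product: 30 (Z)-butylidene butenolide (C8′–OMOM), via mesylate 29 (not isolated)
Conditions: MsCl, Et3N, CH2Cl2, 0 °C; then DBU, rt
Reagents that add atoms: none
Why: Mesylation and E1cB elimination through the acidic C3 hydrogen should give the γ-alkylidene butenolide, the (Z)-isomer (propyl syn to the ring oxygen, away from C4) being the thermodynamically preferred one.

Step 16
Reactants: 30 (Z)-butylidene butenolide
Product: 31 C8′ carbinol
Conditions: Me2BBr, CH2Cl2, −78 °C; then aq. NaHCO3
Reagents that add atoms: none
Why: Bromodimethylborane should cleave the methoxymethyl acetal at low temperature without opening either lactone or adding to the alkylidene butenolide.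

Step 17
Reactants: 31 C8′ carbinol
Product: 32 CNP0423313.1
Conditions: Dess–Martin periodinane, CH2Cl2, 0 °C → rt
Reagents that add atoms: none
Why: Dess–Martin oxidation of the secondary alcohol should give the butanoyl ketone, merging both C8′ epimers, with no epimerisable stereocentre next to the new carbonyl.

**Compound list**

1 | 2-methoxybenzoyl chloride | COc1ccccc1C(Cl)=O | starting material
2 | (R)-2-(methoxymethyl)pyrrolidine | COC[C@H]1CCCN1 | starting material
3 | (R)-(2-methoxyphenyl)[2-(methoxymethyl)pyrrolidin-1-yl]methanone | COc1ccccc1C(=O)N1CCC[C@@H]1COC | intermediate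
4 | 3-bromo-1,1-dimethoxypropane | COC(CCBr)OC | starting material
5 | potassium (2-methoxycyclohexa-2,5-dien-1-ylidene)[(R)-2-(methoxymethyl)pyrrolidin-1-yl]methanolate (amide enolate) | [K+].COC1=CCC=CC1=C([O-])N2CCC[C@@H]2COC | intermediate
6 | [(1S)-1-(3,3-dimethoxypropyl)-2-methoxycyclohexa-2,5-dien-1-yl][(2R)-2-(methoxymethyl)pyrrolidin-1-yl]methanone | COC1=CCC=C[C@]1(CCC(OC)OC)C(=O)N2CCC[C@@H]2COC | intermediate
7 | 3-[(1S)-1-{[(2R)-2-(methoxymethyl)pyrrolidin-1-yl]carbonyl}-2-oxocyclohex-5-en-1-yl]propanal | O=CCC[C@]1(C(=O)N2CCC[C@@H]2COC)C=CCCC1=O | intermediate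
8 | (3aS,7aR)-7a-hydroxy-3a-{[(2R)-2-(methoxymethyl)pyrrolidin-1-yl]carbonyl}-2,3,3a,6,7,7a-hexahydro-1H-inden-1-one (cis-fused α-ketol) | O=C1CC[C@]2(C(=O)N3CCC[C@@H]3COC)C=CCC[C@]12O | intermediate
9 | (3aS,7aS)-3a-{[(2R)-2-(methoxymethyl)pyrrolidin-1-yl]carbonyl}-2,3,3a,6,7,7a-hexahydro-1H-inden-1-one (cis-fused; amide and 7a-H both α) | O=C1CC[C@]2(C(=O)N3CCC[C@@H]3COC)C=CCC[C@H]12 | intermediate
10 | trimethylsilyl enol ether of 9 (C3′(OSiMe3)=C6) | C[Si](C)(C)OC1=CC[C@]2(C(=O)N3CCC[C@@H]3COC)C=CCC[C@H]12 | intermediate
11 | (3aR,7aS)-3a-{[(2R)-2-(methoxymethyl)pyrrolidin-1-yl]carbonyl}-3a,6,7,7a-tetrahydro-1H-inden-1-one (enone C3′=O, C6=C7) | O=C1C=C[C@]2(C(=O)N3CCC[C@@H]3COC)C=CCC[C@H]12 | intermediate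
12 | butanal | CCCC=O | starting material
13 | tributyltin hydride | CCCC[SnH](CCCC)CCCC | starting material
14 | lithium 1-(tributylstannyl)butan-1-olate | [Li+].CCCC([O-])[Sn](CCCC)(CCCC)CCCC | intermediate
15 | tributyl[1-(methoxymethoxy)butyl]stannane (racemic) | CCCC(OCOC)[Sn](CCCC)(CCCC)CCCC | intermediate
16 | 1-(methoxymethoxy)butyllithium | [Li]C(CCC)OCOC | intermediate
17 | lithium alkoxide of the 1,2-adduct (C3′: β-OLi, α-CH(OMOM)Pr; C6=C7; cis-fused; auxiliary amide on C7a′) | [Li+].[O-][C@]1(C(CCC)OCOC)C=C[C@]2(C(=O)N3CCC[C@@H]3COC)C=CCC[C@H]12 | intermediate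
18 | methyl carbonate of the tertiary allylic alcohol (C3′: β-OCO2Me, α-CH(OMOM)Pr; C6=C7) | COC(=O)O[C@]1(C(CCC)OCOC)C=C[C@]2(C(=O)N3CCC[C@@H]3COC)C=CCC[C@H]12 | intermediate
19 | tetronic acid (4-hydroxyfuran-2(5H)-one) | OC1=CC(=O)OC1 | starting material
20 | 4-hydroxy-3-(ring B C7)-furan-2(5H)-one: C7 carries the tetronic acid on the β face and H on α; C6=C3′ with CH(OMOM)Pr on C3′; C3a′-H α; amide on C7a′ α | O=C1OCC(O)=C1[C@H]1C=C(C(CCC)OCOC)[C@H]2CCC=C[C@@]12C(=O)N3CCC[C@@H]3COC | intermediate
21 | 4-trifluoromethanesulfonate of 20 | O=C1OCC(OS(=O)(=O)C(F)(F)F)=C1[C@H]1C=C(C(CCC)OCOC)[C@H]2CCC=C[C@@]12C(=O)N3CCC[C@@H]3COC | intermediate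
22 | tributyl(vinyl)stannane | C=C[Sn](CCCC)(CCCC)CCCC | starting material
23 | 4-vinyl analogue of 21 (3-substituted 4-vinylfuran-2(5H)-one) | O=C1OCC(C=C)=C1[C@H]1C=C(C(CCC)OCOC)[C@H]2CCC=C[C@@]12C(=O)N3CCC[C@@H]3COC | intermediate
24 | cyclic iminium ether iodide (O2′–C3′ bond formed; C1′=N+ of the pyrrolidine; 6β-iodo) | [I-].C=CC1=C([C@H]2[C@@H](I)[C@]3(C(CCC)OCOC)OC(=[N+]5CCC[C@@H]5COC)[C@]24C=CCC[C@H]34)C(=O)OC1 | intermediate
25 | iodolactone: 2-oxabicyclo[2.2.1]heptan-3-one bridging C7a′ and C3′ on the α face; 6β-iodo; 7β-(4-vinyl-2-oxo-2,5-dihydrofuran-3-yl); C3′β-CH(OMOM)Pr; ring C fused at C7a′–C3a′ | C=CC1=C([C@H]2[C@@H](I)[C@]3(C(CCC)OCOC)OC(=O)[C@]24C=CCC[C@H]34)C(=O)OC1 | intermediate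
26 | pentacyclic bis-lactone: target skeleton with C3 as CH2 and C8′ as CH(OMOM) | C1OC(=O)C2=C1CC[C@@H]1[C@H]2[C@]23C=CCC[C@@H]2[C@@]1(C(CCC)OCOC)OC3=O | intermediate
27 | 2-(tert-butyldimethylsilyloxy)furan derived from the butenolide of 26 | CC(C)(C)[Si](C)(C)Oc1occ2c1[C@@H]1[C@]34C=CCC[C@@H]3[C@](OC4=O)(C(CCC)OCOC)[C@@H]1CC2 | intermediate
28 | C3-(1-hydroxybutyl) butenolide (mixture at C3 and C8) | CCCC(O)C1OC(=O)C2=C1CC[C@@H]1[C@H]2[C@]23C=CCC[C@@H]2[C@@]1(C(CCC)OCOC)OC3=O | intermediate
29 | methanesulfonate of 28 | CCCC(OS(C)(=O)=O)C1OC(=O)C2=C1CC[C@@H]1[C@H]2[C@]23C=CCC[C@@H]2[C@@]1(C(CCC)OCOC)OC3=O | intermediate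
30 | (Z)-3-butylidene compound with C8′–OMOM | CCC/C=C1\OC(=O)C2=C1CC[C@@H]1[C@H]2[C@]23C=CCC[C@@H]2[C@@]1(C(CCC)OCOC)OC3=O | intermediate
31 | (Z)-3-butylidene compound with C8′–OH | CCC/C=C1\OC(=O)C2=C1CC[C@@H]1[C@H]2[C@]23C=CCC[C@@H]2[C@@]1(C(O)CCC)OC3=O | intermediate
32 | CNP0423313.1 | CCC/C=C1\OC(=O)C2=C1CC[C@@H]1[C@H]2[C@]23C=CCC[C@@H]2[C@@]1(C(=O)CCC)OC3=O | target

**Step count and risks**

Total step count: 17. Longest linear sequence: 16 (steps 1–6 and 8–17; step 7 is a one-step side branch).

Steps most likely to fail:

Step 9. The hindered π-allylpalladium intermediate may lose a β-hydrogen to give a cyclopentadiene, or may be attacked at oxygen or on the wrong face; any carbinol epimer from step 8 would lead to the C7 epimer. Fallback, from 11 back to 20: enone 11 is treated with organolithium 16 as in step 8, but the alkoxide is quenched with acetyl chloride to give the tertiary allylic acetate F1. Ireland–Claisen rearrangement (LDA, TMSCl, THF, −78 °C → 60 °C, aqueous work-up) transfers the acetate carbon suprafacially from the β oxygen on C3′ to C7 and gives the C7β acetic acid F2 with the same C6=C3′ alkene. Alkylation of the carboxylate with ethyl bromoacetate (K2CO3, DMF) gives the glycolate ester F3, and Dieckmann cyclisation (KOtBu, THF) closes the tetronic acid ring and returns to 20.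

Step 12. The iodonium may be captured on the cyclohexene π bond (amide participation on ring C), opened at C6 instead of C3′, or iodine may be consumed by the dienyl lactone. Fallback, from 23 back to 26: the lactone is closed by selenium-based cyclofunctionalisation, which is reversible and therefore under thermodynamic rather than kinetic control. Compound 23 with PhSeCl (CH2Cl2, −78 °C, then water) should give the 6β-phenylselenide lactone F4 with release of the auxiliary. F4 serves as the radical precursor under the conditions of step 13 and returns to 26.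

Step 13. The C6 radical may be reduced before it cyclises, may close 5-exo, or the silyl radical may start chain addition to the dienyl lactone. Fallback, from 25 back to 26: ring A is closed without a hydrogen donor by a Pd-catalysed alkyl Heck-type cyclisation of the iodide (Pd(PPh3)4, Cy2NMe, PhH, 110 °C). This ends by β-hydride elimination and gives the ring-A diene F5 (C4=C5 retained next to C3a=C7a). A copper hydride 1,6-reduction of this dienyl lactone (hexameric triphenylphosphine copper hydride, wet benzene) then saturates C4–C5 and returns to 26.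

Further compounds
F1 | step 9 | tertiary allylic acetate (C3′: β-OAc, α-CH(OMOM)Pr; C6=C7) | CC(=O)O[C@]1(C(CCC)OCOC)C=C[C@]2(C(=O)N3CCC[C@@H]3COC)C=CCC[C@H]12
F2 | step 9 | C7β acetic acid (C6=C3′; amide on C7a′) | OC(=O)C[C@H]1C=C(C(CCC)OCOC)[C@H]2CCC=C[C@@]12C(=O)N3CCC[C@@H]3COC
F3 | step 9 | 2-ethoxy-2-oxoethyl ester of F2 | CCOC(=O)COC(=O)C[C@H]1C=C(C(CCC)OCOC)[C@H]2CCC=C[C@@]12C(=O)N3CCC[C@@H]3COC
F4 | step 12 | 6β-phenylselanyl bridged lactone (selenium analogue of 25) | C=CC1=C([C@H]2[C@@H]([Se]c5ccccc5)[C@]3(C(CCC)OCOC)OC(=O)[C@]24C=CCC[C@H]34)C(=O)OC1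
F5 | step 13 | ring-A diene (C4=C5 and C3a=C7a; otherwise as 26) | C1OC(=O)C2=C1C=C[C@@H]1[C@H]2[C@]23C=CCC[C@@H]2[C@@]1(C(CCC)OCOC)OC3=O
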